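**The vessel.** In the closed, stirred vessel, Thursday's run flattens near 0.0264 M from a charge of 0.0500 M of each partner, and that flattening is the thing to watch.

| flask | starting material | coupling partner | catalyst | time |
|---|---|---|---|---|
| Thursday's | 0.0500 M | 0.0500 M | 5.00 × 10⁻⁴ M |  |
| Monday's | 0.0250 M | 0.0250 M | 5.00 × 10⁻⁴ M |  |
| Friday's | 0.100 M | 0.0500 M | 5.00 × 10⁻⁴ M |  |
| Tuesday's | 0.0500 M | 0.0500 M | 7.50 × 10⁻⁴ M |  |
| Saturday's | 0.0500 M | 0.0500 M | 0.00150 M | 5.2 min |

| run | time / min | [product] / M |
|---|---|---|
| Thursday's run | 0.65 | 0.0109 |
| Thursday's run | 1.3 | 0.0181 |
| Thursday's run | 1.9 | 0.0202 |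
| Thursday's run | 2.6 | 0.0230 |
| Thursday's run | 3.2 | 0.0241 |
| Thursday's run | 3.9 | 0.0258 |
| Thursday's run | 4.5 | 0.0267 |
| Thursday's run | 5.2 | 0.0264 |
| Monday's run | 0.65 | 0.0047 |
| Monday's run | 1.3 | 0.0072 |
| Monday's run | 1.9 | 0.0086 |
| Monday's run | 2.6 | 0.0091 |
| Monday's run | 3.2 | 0.0105 |
| Monday's run | 3.9 | 0.0106 |
| Monday's run | 4.5 | 0.0104 |
| Monday's run | 5.2 | 0.0114 |
| Friday's run | 0.65 | 0.0122 |
| Friday's run | 1.3 | 0.0196 |
| Friday's run | 1.9 | 0.0236 |
| Friday's run | 2.6 | 0.0261 |
| Friday's run | 3.2 | 0.0280 |
| Friday's run | 3.9 | 0.0283 |
| Friday's run | 4.5 | 0.0296 |
| Friday's run | 5.2 | 0.0297 |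
| Tuesday's run | 0.65 | 0.0148 |
| Tuesday's run | 1.3 | 0.0229 |
| Tuesday's run | 1.9 | 0.0263 |
| Tuesday's run | 2.6 | 0.0281 |
| Tuesday's run | 3.2 | 0.0292 |
| Tuesday's run | 3.9 | 0.0305 |
| Tuesday's run | 4.5 | 0.0301 |
| Tuesday's run | 5.2 | 0.0315 |

(each reading ± 4 × 10⁻⁴ M)

- Overall: starting material + coupling partner -> product, with catalyst as catalyst.
- Constant volume, constant temperature.
- Bound and free are read together.
- An order is taken over about fifteen percent of the charge, up and down.

- the power of [coupling partner] that the first rate follows, about the charge of the Thursday's run; measure it at two percent of starting material made into product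
- the power of [starting material] that the first rate follows, about the charge of the Thursday's run; measure it at two percent of starting material made into product (one fixed amount of product, the same in the runs compared)
- product in the Saturday's run at 5.2 min, as a share of the starting material charged

**Two extremes.** In one extreme, Thursday's flattening is a mere slowing and Saturday's run ends at the full charge. In the other, it is a balance that catalyst cannot shift, and Saturday's run copies Thursday's share, 52.8%. The first fails on Thursday's last two readings, which differ by less than the scatter. The second fails on Tuesday's run, which has the same charge and more catalyst and reads 0.0315 M, higher than Thursday's 0.0264 M.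

**A race.** Between them I put a race: coupling partner goes to product at a rate that follows catalyst, and leaves by a route that ignores catalyst. Friday's run, with 2.00 times the starting material, still reads 0.0297 M, so I count against the coupling partner. Thursday's last reading gives 1.12 for the split odds ω, a selectivity factor: product divided by coupling partner charged and not found as product. At one charge and one reading time, I take ω to scale with catalyst. For Tuesday's run that gives 1.68, a share of 62.7%, and the reading is 63.0%. For Saturday's run it gives 3.36, a share of 77.0%. Friday's first reading, 0.0122 M, stands above Thursday's 0.0109 M, so I expect the odds to drift down as starting material is used. By this share Saturday's run uses more of it than Thursday's run, so I commit to just under 77.0%.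

**The forecast.** It gives 0.97 (0.8 to 1.15) for the order in coupling partner, 0.2 (0.05 to 0.4) for the order in starting material, and 72% (65% to 79%) for Saturday's run, a share lower than mine. Its grounds: “This points to catalyst death, not equilibrium.”

**The result.** The orders come out at 1.0 in coupling partner and 0.29 in starting material, and Saturday's run gives 75.9%.

    catalyst + starting material ⇌ catalyst-substrate complex, settled at all times (53.00 /M)
    catalyst-substrate complex + coupling partner → product + catalyst + by-product (1188 /M/min)
    coupling partner → lost reagent (0.3216 /min)

**The drain.** Saturday's run comes short of the full charge at 5.2 min mainly through coupling partner leaving for lost reagent. Its split odds ω at that time are 3.16, against the 3.36 I scaled from Thursday's 1.12. With that path taken away, Saturday's run gives 94.2% instead of 75.9%, a gain of 18 percentage points.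

The runs are calculated on assumed constants.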